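**Retrosynthetic overview**

1. Pyranone C3–CH2 bond: Pd(0) C-allylation of triacetic acid lactone 13 with allylic alcohol 12 (last step; the pyranone ring is bought).
2. Ring-CH2–CH2 bond: α-sulfonyl carbanion of ring sulfone 7 plus (2E,6E)-8-bromogeranyl acetate 10, then reductive desulfonylation.
3. The only ring made (the methylenecyclohexanol) is closed before the other chain olefins exist, so polycyclization is impossible: cathodically driven Ti(III) epoxide opening/6-endo radical cyclization of epoxy allyl sulfone 6.
4. 6 comes from D-glutamic-acid-derived lactone ester 1: 2 MeMgBr, lactone → alkyne, carboalumination/CH2O, allylic sulfonylation, mesylate → epoxide with inversion.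
5. Stereochemistry: the carbinol carbon is bought in 1 (inverted once); it sets the ring CH centre in the cyclization.

Assumption: ester 1 is bought as a catalog compound (if only the free acid is stocked, Fischer esterification adds one step). Compound 11 is carried as a mixture of epimers at the sulfone carbon, which is removed in Step 10.

**Route**

Step 1
Reactants: 1, ethyl (2R)-5-oxooxolane-2-carboxylate
Product: 2, (5R)-5-(2-hydroxypropan-2-yl)oxolan-2-one
Conditions: MeMgBr (2.1 equiv), THF, −78 → −40 °C; aq. NH4Cl
Reagents that add atoms: methylmagnesium bromide, C[Mg]Br (two CH3)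
Why: Double Grignard addition to the α-alkoxy-activated ester, which reacts faster than the γ-lactone at low temperature (the intermediate ketone faster still); the stereocentre is not touched.

Step 2
Reactants: 2, (5R)-5-(2-hydroxypropan-2-yl)oxolan-2-one
Product: 3, (3R)-2-methylhept-6-yne-2,3-diol
Conditions: DIBAL-H (2.1 equiv), CH2Cl2, −78 °C; then MeOH, K2CO3, dimethyl (1-diazo-2-oxopropyl)phosphonate, rt
Reagents that add atoms: Ohira–Bestmann reagent, COP(=O)(OC)C(=[N+]=[N-])C(C)=O (one carbon, the alkyne CH)
Why: Lactone-to-lactol reduction followed by Seyferth–Gilbert/Ohira–Bestmann homologation of the open hydroxy-aldehyde gives the terminal alkyne without touching the carbinol centre.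

Step 3
Reactants: 3, (3R)-2-methylhept-6-yne-2,3-diol
Product: 4, (2E,6R)-3,7-dimethyloct-2-ene-1,6,7-triol
Conditions: AlMe3 (5 equiv), Cp2ZrCl2 (0.5 equiv), CH2Cl2, 0 °C → rt; then n-BuLi, THF, −78 °C; (CH2O)n, → rt
Reagents that add atoms: trimethylaluminium, C[Al](C)C (CH3); paraformaldehyde, C=O (CH2OH)
Why: Negishi Zr-catalyzed syn-carboalumination puts Me on the internal alkyne carbon, and trapping the alkenylalanate with formaldehyde retains geometry, giving the E-trisubstituted allylic alcohol (the diol rides through as aluminium alkoxides).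

Step 4
Reactants: 4, (2E,6R)-3,7-dimethyloct-2-ene-1,6,7-triol
Product: 5, (3R,6E)-2,6-dimethyl-8-(phenylsulfonyl)oct-6-ene-2,3-diol
Conditions: PhSO2Na (1.5 equiv), Pd(OAc)2 (5 mol%), PPh3 (20 mol%), Et3B (3 equiv), DMF, 50 °C
Reagents that add atoms: sodium benzenesulfinate, [Na+].[O-]S(=O)c1ccccc1 (PhSO2)
Why: Borane-assisted Pd-catalyzed dehydrative allylic substitution (Tsuji–Trost) ionizes only the allylic OH and gives the linear primary sulfone; the E geometry holds because σ-Pd at the tertiary allyl terminus is disfavoured.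

Step 5
Reactants: 5, (3R,6E)-2,6-dimethyl-8-(phenylsulfonyl)oct-6-ene-2,3-diol
Product: 6, (3S)-2,2-dimethyl-3-[(3E)-3-methyl-5-(phenylsulfonyl)pent-3-en-1-yl]oxirane
Conditions: MsCl (1.2 equiv), pyridine, CH2Cl2, 0 °C; then K2CO3, MeOH, rt
Reagents that add atoms: none (the mesylate is displaced)
Why: Selective mesylation of the secondary OH and intramolecular SN2 (Williamson) closure by the tertiary alkoxide invert the carbinol carbon cleanly, converting the (R)-diol into the (S)-epoxide.

Step 6
Reactants: 6, (3S)-2,2-dimethyl-3-[(3E)-3-methyl-5-(phenylsulfonyl)pent-3-en-1-yl]oxirane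
Product: 7, (1S,3R)-2,2-dimethyl-4-methylidene-3-[(phenylsulfonyl)methyl]cyclohexan-1-ol
Conditions: Cp2TiCl2 (20 mol%), TMSCl (2.5 equiv), 2,4,6-collidine (3.5 equiv), nBu4NPF6 (0.1 M), THF, undivided cell, RVC cathode/Zn anode, −1.0 V vs Ag/AgCl (about 1.3 F/mol), rt; then K2CO3, MeOH (cleaves the TMS ether)
Reagents that add atoms: none (TMSCl gives only a transient silyl ether)
Why: Proposed new method: cathodically regenerated Cp2Ti(III)Cl (electrode instead of metal powder, so no H-atom donor is present and the Ti(III) level is set by the potential) opens the epoxide at the tertiary C–O bond to a β-titanoxy tertiary radical, which closes 6-endo-trig onto the E-trisubstituted alkene through a chair transition state (OTi and CH2SO2Ph both equatorial, hence 1,3-cis and C3 = R under control of the bought carbinol centre), and the resulting tertiary ring radical is dehydrogenated at its methyl group by a second Cp2TiCl (mixed disproportionation, H2 loss) to the exocyclic alkene while TMSCl/collidine releases Cp2TiCl2 from the alkoxide; the closest known chemistry is the Mn-driven catalytic Ti(III) (Nugent–RajanBabu-type) cyclization of epoxypolyprenes and electro-/photoreductive titanocene catalysis of 5-exo epoxide radical cyclizations.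

Step 7
Reactants: 8, geranyl acetate [(2E)-3,7-dimethylocta-2,6-dien-1-yl acetate]
Product: 9, (2E,6E)-8-hydroxy-3,7-dimethylocta-2,6-dien-1-yl acetate
Conditions: SeO2 (0.3 equiv), t-BuOOH (3 equiv), salicylic acid (0.1 equiv), CH2Cl2, rt; NaBH4, MeOH, 0 °C (returns over-oxidized enal)
Reagents that add atoms: selenium dioxide, O=[Se]=O, with tert-butyl hydroperoxide, CC(C)(C)OO (the allylic O)
Why: Catalytic SeO2 allylic oxidation (ene/[2,3] sequence) is selective for the E-methyl of the terminal trisubstituted alkene, the 2,3-alkene being deactivated by the allylic acetate.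

Step 8
Reactants: 9, (2E,6E)-8-hydroxy-3,7-dimethylocta-2,6-dien-1-yl acetate
Product: 10, (2E,6E)-8-bromo-3,7-dimethylocta-2,6-dien-1-yl acetate
Conditions: CBr4, PPh3, CH2Cl2, 0 °C
Reagents that add atoms: carbon tetrabromide, BrC(Br)(Br)Br (Br)
Why: Appel bromination of the primary allylic alcohol proceeds by SN2 at the CH2 carbon without allylic transposition or loss of E geometry.

Step 9
Reactants: 7, (1S,3R)-2,2-dimethyl-4-methylidene-3-[(phenylsulfonyl)methyl]cyclohexan-1-ol; 10, (2E,6E)-8-bromo-3,7-dimethylocta-2,6-dien-1-yl acetate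
Product: 11, (2E,6E)-9-[(1R,3S)-3-hydroxy-2,2-dimethyl-6-methylidenecyclohexyl]-3,7-dimethyl-9-(phenylsulfonyl)nona-2,6-dien-1-yl acetate (epimers at C9)
Conditions: 7, n-BuLi (2.1 equiv), THF–DMPU, −78 °C; then 10 (1.2 equiv), −78 → −40 °C
Reagents that add atoms: none
Why: The O,C-dianion's soft α-sulfonyl carbanion alkylates the primary allylic bromide by SN2 (Julia-type sulfone alkylation) with retention of both E olefins, the acetate surviving at low temperature; the ring stereocentres are not acidic and stay intact.

Step 10
Reactants: 11, the C9-sulfonyl acetate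
Product: 12, (1S,3R)-3-[(3E,7E)-9-hydroxy-3,7-dimethylnona-3,7-dien-1-yl]-2,2-dimethyl-4-methylidenecyclohexan-1-ol
Conditions: Mg turnings (excess), MeOH, 50 °C
Reagents that add atoms: none
Why: Dissolving-metal (SET) reductive desulfonylation removes the non-allylic sulfone without touching isolated alkenes, and the Mg(OMe)2 formed methanolyses the acetate to the free allylic alcohol.

Step 11
Reactants: 12, the allylic alcohol above; 13, 4-hydroxy-6-methyl-2H-pyran-2-one (triacetic acid lactone, 3 equiv)
Product: 14, sartorypyrone D, 4-hydroxy-3-[(2E,6E)-9-[(1R,3S)-3-hydroxy-2,2-dimethyl-6-methylidenecyclohexyl]-3,7-dimethylnona-2,6-dien-1-yl]-6-methyl-2H-pyran-2-one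
Conditions: Pd(PPh3)4 (5 mol%), toluene, 80 °C
Reagents that add atoms: none
Why: Tsuji–Trost C-allylation in which the acidic hydroxypyranone (pKa about 5) activates the allylic alcohol and its stabilized C3 carbon attacks the primary terminus of the π-allyl (O-allylation is reversible), giving the linear E product; the secondary alcohol and exocyclic alkene are inert.

**Compound list**

1 | ethyl (2R)-5-oxooxolane-2-carboxylate | CCOC(=O)[C@H]1CCC(=O)O1 | starting material
2 | (5R)-5-(2-hydroxypropan-2-yl)oxolan-2-one | CC(C)(O)[C@H]1CCC(=O)O1 | intermediate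
3 | (3R)-2-methylhept-6-yne-2,3-diol | CC(C)(O)[C@H](O)CCC#C | intermediate
4 | (2E,6R)-3,7-dimethyloct-2-ene-1,6,7-triol | CC(C)(O)[C@H](O)CC/C(C)=C/CO | intermediate
5 | (3R,6E)-2,6-dimethyl-8-(phenylsulfonyl)oct-6-ene-2,3-diol | CC(C)(O)[C@H](O)CC/C(C)=C/CS(=O)(=O)c1ccccc1 | intermediate
6 | (3S)-2,2-dimethyl-3-[(3E)-3-methyl-5-(phenylsulfonyl)pent-3-en-1-yl]oxirane | CC1(C)O[C@H]1CC/C(C)=C/CS(=O)(=O)c1ccccc1 | intermediate
7 | (1S,3R)-2,2-dimethyl-4-methylidene-3-[(phenylsulfonyl)methyl]cyclohexan-1-ol | C=C1CC[C@H](O)C(C)(C)[C@@H]1CS(=O)(=O)c1ccccc1 | intermediate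
8 | geranyl acetate | CC(C)=CCC/C(C)=C/COC(C)=O | starting material
9 | (2E,6E)-8-hydroxy-3,7-dimethylocta-2,6-dien-1-yl acetate | OC/C(C)=C/CC/C(C)=C/COC(C)=O | intermediate
10 | (2E,6E)-8-bromo-3,7-dimethylocta-2,6-dien-1-yl acetate | BrC/C(C)=C/CC/C(C)=C/COC(C)=O | intermediate
11 | (2E,6E)-9-[(1R,3S)-3-hydroxy-2,2-dimethyl-6-methylidenecyclohexyl]-3,7-dimethyl-9-(phenylsulfonyl)nona-2,6-dien-1-yl acetate (C9 epimers) | C=C1CC[C@H](O)C(C)(C)[C@@H]1C(C/C(C)=C/CC/C(C)=C/COC(C)=O)S(=O)(=O)c1ccccc1 | intermediate
12 | (1S,3R)-3-[(3E,7E)-9-hydroxy-3,7-dimethylnona-3,7-dien-1-yl]-2,2-dimethyl-4-methylidenecyclohexan-1-ol | C=C1CC[C@H](O)C(C)(C)[C@@H]1CC/C(C)=C/CC/C(C)=C/CO | intermediate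
13 | 4-hydroxy-6-methyl-2H-pyran-2-one (triacetic acid lactone) | Cc1cc(O)cc(=O)o1 | starting material
14 | sartorypyrone D | C=C1CC[C@H](O)C(C)(C)[C@@H]1CC/C(C)=C/CC/C(C)=C/Cc1c(O)cc(C)oc1=O | target

**Totals**

Total steps: 11. Longest linear sequence: 9 (steps 1–6, 9, 10, 11).

**Three steps most likely to fail**

1. Step 6 (proposed new electrochemical Ti(III) cyclization). Risks are epoxide deoxygenation, endo/exo olefin mixtures and poor current efficiency. Fallback with known chemistry: move to the acetate series and metal-powder Ti(III). Acetylate the primary OH of 4, form the epoxide (MsCl; K2CO3/MeOH) and re-acetylate to (S)-6,7-epoxygeranyl acetate. Cyclize with the established Cp2TiCl2/Mn/TMSCl–collidine protocol for this substrate class, then install the sulfone after ring formation (K2CO3/MeOH; I2/PPh3/imidazole; PhSO2Na) to rejoin at 7.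

2. Step 3 (carboalumination/hydroxymethylation on the unprotected diol). Fallback: protect 3 as the acetonide and hydroxymethylate the acetylide (n-BuLi, (CH2O)n). Then use anti-hydroalumination/iodination (Red-Al; I2) and Me2CuLi substitution of the (Z)-3-iodo allylic alcohol to get the same E-trisubstituted allylic alcohol, and deprotect.

3. Step 11 (Pd allylation of the pyranone: C- versus O-allylation, bis-allylation, branched isomer). Fallback: abandon π-allyl chemistry. Convert the allylic OH of 12 selectively to the bromide (CBr4/PPh3, −30 °C) and C3-alkylate the triacetic acid lactone anion (DBU) by SN2, which also keeps the E geometry.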